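**Retrosynthetic overview**
1. The epoxide comes last, by hydroxyl-directed Sharpless epoxidation of the 1(10)-alkene of a 14-hydroxy heliangolide; the 8-isobutyrate comes from Mitsunobu inversion of the 8-epi carbinol.
2. The ten-membered carbocycle is closed at C7–C8 by an intramolecular Barbier allylation: an allylindium made from a 3-(bromomethyl)butenolide (butenolide β-carbon as donor) adds to the C8 aldehyde, which is held as a lactol with the C14 hydroxyl. This step sets C7, C8 and the exo-methylene lactone.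
3. The butenolide (C6 stereocentre) comes from a catalytic asymmetric Ni/Cr coupling of a Z-enal with methyl (Z)-2-(hydroxymethyl)-3-iodoacrylate, then lactonisation and Appel bromination.
4. The Z,Z-chain comes from Still–Gennari olefination of the aldehyde obtained by ozonolysis of neryl acetate; reduction and acetal exchange tie C14–OH and C8 into an oxolane acetal.
5. Ring order: oxolane acetal (temporary) → butenolide → ten-membered ring → epoxide.

Assumption: positions are given in germacrane numbering (C1–C15); the acetal carbon of the oxolane intermediates is an epimer mixture of no consequence, and it becomes the C8 aldehyde carbon in the ring-closing step.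

**Step 1**
Reactants: 1 methyl 2-[bis(2,2,2-trifluoroethoxy)phosphoryl]acetate; 2 2-bromo-1,1-dimethoxyethane
Product: 3 methyl 2-[bis(2,2,2-trifluoroethoxy)phosphoryl]-4,4-dimethoxybutanoate (racemic)
Conditions: NaH, DMSO, rt; then 2, NaI (10 mol %), 65 °C
Reagents that add atoms: none
Why: SN2 C-alkylation of the stabilised phosphonoacetate anion (iodide-catalysed) gives the α-substituted Still–Gennari reagent, and the more hindered product anion resists a second alkylation.

**Step 2**
Reactants: 4 neryl acetate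
Product: 5 (2Z)-3-methyl-6-oxohex-2-en-1-yl acetate
Conditions: O3 (1.0 equiv), pyridine, CH2Cl2, −78 °C; then Me2S
Reagents that add atoms: ozone [O-][O+]=O
Why: Chemoselective ozonolysis cleaves the electron-rich isopropylidene alkene, while the alkene deactivated by the allylic acetate survives with its Z geometry.

**Step 3**
Reactants: 5 (2Z)-3-methyl-6-oxohex-2-en-1-yl acetate; 3 methyl 2-[bis(2,2,2-trifluoroethoxy)phosphoryl]-4,4-dimethoxybutanoate
Product: 6 methyl (2Z,6Z)-8-(acetyloxy)-2-(2,2-dimethoxyethyl)-6-methylocta-2,6-dienoate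
Conditions: 3, KN(SiMe3)2, 18-crown-6, THF, −78 °C; then 5
Reagents that add atoms: none
Why: Still–Gennari (Z-selective Horner–Wadsworth–Emmons) olefination: fast elimination from the kinetic adduct of the trifluoroethyl phosphonate places the C2 chain cis to the ester carbon (future C14) and trans to the C9 arm.

**Step 4**
Reactants: 6 methyl (2Z,6Z)-8-(acetyloxy)-2-(2,2-dimethoxyethyl)-6-methylocta-2,6-dienoate
Product: 8 (2Z)-6-[(3Z)-5-methoxyoxolan-3-ylidene]-3-methylhex-2-en-1-ol, via acetal diol 7 (not isolated)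
Conditions: i-Bu2AlH (5.5 equiv), CH2Cl2, −78 → 0 °C, aq. KNaC4H4O6 work-up; crude 7, PPTS (10 mol %), MeOH, rt
Reagents that add atoms: none
Why: Hydride reduction of ester and acetate, then acid-catalysed intramolecular transacetalisation to the five-membered mixed acetal, masks the C14 hydroxyl and the C8 aldehyde together and leaves only the C6 allylic alcohol free; the new acetal centre is an epimer mixture that is lost later.

**Step 5**
Reactants: 8 (2Z)-6-[(3Z)-5-methoxyoxolan-3-ylidene]-3-methylhex-2-en-1-ol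
Product: 9 (2Z)-6-[(3Z)-5-methoxyoxolan-3-ylidene]-3-methylhex-2-enal
Conditions: MnO2 (15 equiv), CH2Cl2, rt, dark
Reagents that add atoms: none
Why: Allylic oxidation with manganese dioxide gives the Z-enal without Z/E isomerisation, as in nerol to neral.

**Step 6**
Reactants: 10 methyl propiolate; 11 formaldehyde (monomer from cracked paraformaldehyde)
Product: 12 methyl (2Z)-2-(hydroxymethyl)-3-iodoprop-2-enoate
Conditions: MgI2 (1.2 equiv), CH2Cl2, 0 °C
Reagents that add atoms: magnesium diiodide [Mg+2].[I-].[I-]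
Why: Halo-aldol (β-iodo Morita–Baylis–Hillman) reaction: iodide adds to the ynoate, the β-iodoallenolate is hydroxymethylated at the α-carbon, and kinetic control at 0 °C gives the Z isomer with iodine cis to the ester.

**Step 7**
Reactants: 9 (2Z)-6-[(3Z)-5-methoxyoxolan-3-ylidene]-3-methylhex-2-enal; 12 methyl (2Z)-2-(hydroxymethyl)-3-iodoprop-2-enoate
Product: 14 (5R)-3-(hydroxymethyl)-5-{(1Z)-5-[(3Z)-5-methoxyoxolan-3-ylidene]-2-methylpent-1-en-1-yl}furan-2(5H)-one, via hydroxy ester 13 (not isolated)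
Conditions: CrCl2 (10 mol %), Kishi oxazoline–sulfonamide ligand (11 mol %, the enantiomer that gives Si-face attack), proton sponge (10 mol %), NiCl2·(2,9-dimethyl-1,10-phenanthroline) (2 mol %), Mn powder, Cp2ZrCl2, LiCl, MeCN, rt; then PPTS (cat.), CH2Cl2, rt
Reagents that add atoms: none
Why: Catalytic asymmetric Nozaki–Hiyama–Kishi vinylation: zerovalent nickel inserts into the C–I bond, the vinyl group passes to the chiral sulfonamide-bound chromium and adds 1,2 to the Si face of the enal (6R), and the resulting Z γ-hydroxy ester lactonises to the butenolide.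

**Step 8**
Reactants: 14 (5R)-3-(hydroxymethyl)-5-{(1Z)-5-[(3Z)-5-methoxyoxolan-3-ylidene]-2-methylpent-1-en-1-yl}furan-2(5H)-one
Product: 15 (5R)-3-(bromomethyl)-5-{(1Z)-5-[(3Z)-5-methoxyoxolan-3-ylidene]-2-methylpent-1-en-1-yl}furan-2(5H)-one
Conditions: CBr4, PPh3, CH2Cl2, 0 °C
Reagents that add atoms: carbon tetrabromide BrC(Br)(Br)Br
Why: Appel bromination of the primary allylic alcohol under neutral conditions leaves the acetal and the base-sensitive C6 centre untouched.

**Step 9 (key step)**
Reactants: 15 (5R)-3-(bromomethyl)-5-{(1Z)-5-[(3Z)-5-methoxyoxolan-3-ylidene]-2-methylpent-1-en-1-yl}furan-2(5H)-one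
Product: 17 (3aR,4S,6Z,10Z,11aR)-4-hydroxy-6-(hydroxymethyl)-10-methyl-3-methylidene-3a,4,5,8,9,11a-hexahydrocyclodeca[b]furan-2(3H)-one, via lactol 16 (not isolated)
Conditions: 0.1 M aq. HCl–THF (1:4), rt, 1 h; then syringe-pump addition (10 h) to In powder (3 equiv), THF–H2O (4:1), 40 °C, final 0.002 M
Reagents that add atoms: water O
Why: Proposed new method: acid opens the mixed acetal to lactol 16, whose open hydroxy-aldehyde form is trapped intramolecularly by the allylindium made from the bromide, in which the butenolide β-carbon C7 (normally an acceptor) is the donor and attacks the aldehyde carbon C8 with allylic transposition (Barbier-type SE2′ allylation), closing the ten-membered ring and unveiling the exo-methylene lactone; the tether on C6 is expected to force attack anti to the C6–C5 bond (trans ring fusion, 7R), and a chair six-membered transition state with the ring chain pseudo-equatorial is expected to give the 8S carbinol; the closest known reactions are the zinc- or indium-mediated intermolecular Barbier reactions of 3-(bromomethyl)furan-2(5H)-ones with aldehydes, indium-mediated 2-(bromomethyl)acrylate additions to unprotected lactols, and CrCl2-mediated macrocyclic allylations that close germacranolide rings.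

**Step 10**
Reactants: 17 (3aR,4S,6Z,10Z,11aR)-4-hydroxy-6-(hydroxymethyl)-10-methyl-3-methylidene-3a,4,5,8,9,11a-hexahydrocyclodeca[b]furan-2(3H)-one
Product: 18 (3aR,4S,6Z,10Z,11aR)-6-({[tert-butyl(dimethyl)silyl]oxy}methyl)-4-hydroxy-10-methyl-3-methylidene-3a,4,5,8,9,11a-hexahydrocyclodeca[b]furan-2(3H)-one
Conditions: TBSCl (1.05 equiv), imidazole, CH2Cl2, −20 → 0 °C
Reagents that add atoms: tert-butyldimethylsilyl chloride CC(C)(C)[Si](C)(C)Cl
Why: Selective silylation of the primary allylic C14 hydroxyl over the hindered secondary C8 hydroxyl.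

**Step 11**
Reactants: 18 (3aR,4S,6Z,10Z,11aR)-6-({[tert-butyl(dimethyl)silyl]oxy}methyl)-4-hydroxy-10-methyl-3-methylidene-3a,4,5,8,9,11a-hexahydrocyclodeca[b]furan-2(3H)-one; 19 isobutyric acid
Product: 20 (3aR,4R,6Z,10Z,11aR)-6-({[tert-butyl(dimethyl)silyl]oxy}methyl)-10-methyl-3-methylidene-2-oxo-2,3,3a,4,5,8,9,11a-octahydrocyclodeca[b]furan-4-yl 2-methylpropanoate
Conditions: PPh3 and DIAD premixed, toluene, 0 °C; then 18 and 19, 0 °C → rt
Reagents that add atoms: none
Why: Mitsunobu esterification: the alkoxyphosphonium of the 8S carbinol is displaced by isobutyrate in an SN2 reaction with inversion, which installs the ester and sets 8R in one operation.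

**Step 12**
Reactants: 20 (3aR,4R,6Z,10Z,11aR)-6-({[tert-butyl(dimethyl)silyl]oxy}methyl)-10-methyl-3-methylidene-2-oxo-2,3,3a,4,5,8,9,11a-octahydrocyclodeca[b]furan-4-yl 2-methylpropanoate
Product: 21 (3aR,4R,6Z,10Z,11aR)-6-(hydroxymethyl)-10-methyl-3-methylidene-2-oxo-2,3,3a,4,5,8,9,11a-octahydrocyclodeca[b]furan-4-yl 2-methylpropanoate
Conditions: HF·pyridine, THF, 0 °C
Reagents that add atoms: none
Why: Fluoride-mediated desilylation under weakly acidic conditions spares the exo-methylene lactone and the isobutyrate.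

**Step 13**
Reactants: 21 (3aR,4R,6Z,10Z,11aR)-6-(hydroxymethyl)-10-methyl-3-methylidene-2-oxo-2,3,3a,4,5,8,9,11a-octahydrocyclodeca[b]furan-4-yl 2-methylpropanoate
Product: 22 CNP0247143.1, (1R,6R,7R,8R,10S)-1,10-epoxy-14-hydroxy-8-(2-methylpropanoyloxy)germacra-4(Z),11(13)-dien-12,6-olide
Conditions: Ti(OiPr)4 (20 mol %), L-(+)-diisopropyl tartrate (24 mol %), tert-butyl hydroperoxide (anhydrous, in decane), 4 Å MS, CH2Cl2, −20 °C
Reagents that add atoms: tert-butyl hydroperoxide CC(C)(C)OO
Why: Sharpless asymmetric epoxidation: only the alkene of the titanium-bound allylic alcohol is oxidised, the L-(+)-tartrate delivers oxygen to the face that gives 10S (the same facial sense that gives 2S epoxy alcohols from simple allylic alcohols), and the ring-trans alkene geometry then fixes 1R.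

**Compound list**
1 | methyl 2-[bis(2,2,2-trifluoroethoxy)phosphoryl]acetate | COC(=O)CP(=O)(OCC(F)(F)F)OCC(F)(F)F | starting material
2 | 2-bromo-1,1-dimethoxyethane | COC(CBr)OC | starting material
3 | methyl 2-[bis(2,2,2-trifluoroethoxy)phosphoryl]-4,4-dimethoxybutanoate (racemic) | COC(=O)C(CC(OC)OC)P(=O)(OCC(F)(F)F)OCC(F)(F)F | intermediate
4 | neryl acetate, (2Z)-3,7-dimethylocta-2,6-dien-1-yl acetate | CC(=O)OC/C=C(/C)CCC=C(C)C | starting material
5 | (2Z)-3-methyl-6-oxohex-2-en-1-yl acetate | CC(=O)OC/C=C(/C)CCC=O | intermediate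
6 | methyl (2Z,6Z)-8-(acetyloxy)-2-(2,2-dimethoxyethyl)-6-methylocta-2,6-dienoate | COC(=O)/C(CC(OC)OC)=C\CC/C(C)=C\COC(C)=O | intermediate
7 | (2Z,6Z)-2-(2,2-dimethoxyethyl)-6-methylocta-2,6-diene-1,8-diol | OC/C(CC(OC)OC)=C\CC/C(C)=C\CO | intermediate
8 | (2Z)-6-[(3Z)-5-methoxyoxolan-3-ylidene]-3-methylhex-2-en-1-ol (acetal epimers) | COC1C/C(=C/CC/C(C)=C\CO)CO1 | intermediate
9 | (2Z)-6-[(3Z)-5-methoxyoxolan-3-ylidene]-3-methylhex-2-enal (acetal epimers) | COC1C/C(=C/CC/C(C)=C\C=O)CO1 | intermediate
10 | methyl propiolate | COC(=O)C#C | starting material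
11 | formaldehyde (used as paraformaldehyde) | C=O | starting material
12 | methyl (2Z)-2-(hydroxymethyl)-3-iodoprop-2-enoate | COC(=O)/C(CO)=C\I | intermediate
13 | methyl (2Z,4R,5Z)-4-hydroxy-2-(hydroxymethyl)-9-[(3Z)-5-methoxyoxolan-3-ylidene]-6-methylnona-2,5-dienoate | O[C@H](/C=C(/C)CC/C=C1\COC(OC)C1)/C=C(/CO)C(=O)OC | intermediate
14 | (5R)-3-(hydroxymethyl)-5-{(1Z)-5-[(3Z)-5-methoxyoxolan-3-ylidene]-2-methylpent-1-en-1-yl}furan-2(5H)-one | O=C1O[C@H](/C=C(/C)CC/C=C2\COC(OC)C2)C=C1CO | intermediate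
15 | (5R)-3-(bromomethyl)-5-{(1Z)-5-[(3Z)-5-methoxyoxolan-3-ylidene]-2-methylpent-1-en-1-yl}furan-2(5H)-one | O=C1O[C@H](/C=C(/C)CC/C=C2\COC(OC)C2)C=C1CBr | intermediate
16 | (5R)-3-(bromomethyl)-5-{(1Z)-5-[(3Z)-5-hydroxyoxolan-3-ylidene]-2-methylpent-1-en-1-yl}furan-2(5H)-one (lactol) | O=C1O[C@H](/C=C(/C)CC/C=C2\COC(O)C2)C=C1CBr | intermediate
17 | (3aR,4S,6Z,10Z,11aR)-4-hydroxy-6-(hydroxymethyl)-10-methyl-3-methylidene-3a,4,5,8,9,11a-hexahydrocyclodeca[b]furan-2(3H)-one | C=C1C(=O)O[C@@H]2/C=C(/C)CC/C=C(\CO)C[C@H](O)[C@@H]12 | intermediate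
18 | (3aR,4S,6Z,10Z,11aR)-6-({[tert-butyl(dimethyl)silyl]oxy}methyl)-4-hydroxy-10-methyl-3-methylidene-3a,4,5,8,9,11a-hexahydrocyclodeca[b]furan-2(3H)-one | C=C1C(=O)O[C@@H]2/C=C(/C)CC/C=C(\CO[Si](C)(C)C(C)(C)C)C[C@H](O)[C@@H]12 | intermediate
19 | isobutyric acid | CC(C)C(=O)O | starting material
20 | (3aR,4R,6Z,10Z,11aR)-6-({[tert-butyl(dimethyl)silyl]oxy}methyl)-10-methyl-3-methylidene-2-oxo-2,3,3a,4,5,8,9,11a-octahydrocyclodeca[b]furan-4-yl 2-methylpropanoate | C=C1C(=O)O[C@@H]2/C=C(/C)CC/C=C(\CO[Si](C)(C)C(C)(C)C)C[C@@H](OC(=O)C(C)C)[C@@H]12 | intermediate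
21 | (3aR,4R,6Z,10Z,11aR)-6-(hydroxymethyl)-10-methyl-3-methylidene-2-oxo-2,3,3a,4,5,8,9,11a-octahydrocyclodeca[b]furan-4-yl 2-methylpropanoate | C=C1C(=O)O[C@@H]2/C=C(/C)CC/C=C(\CO)C[C@@H](OC(=O)C(C)C)[C@@H]12 | intermediate
22 | CNP0247143.1, (1R,6R,7R,8R,10S)-1,10-epoxy-14-hydroxy-8-(2-methylpropanoyloxy)germacra-4(Z),11(13)-dien-12,6-olide | C=C1C(=O)O[C@@H]2/C=C(/C)CC[C@H]3O[C@]3(CO)C[C@@H](OC(=O)C(C)C)[C@@H]12 | target

**Step count and risks**
Total: 13 steps. Longest linear sequence: 11 steps (steps 2–5 and 7–13 from neryl acetate); steps 1 and 6 prepare the two coupling partners.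

The three steps most likely to fail:

Step 9 (ring closure). A ten-membered ring is formed against dimerisation and protonation of the allylindium, and the sense at C7 and C8 rests on a transition-state model. Fallback, from 14 back to 17: close the same bond as a ketyl–olefin coupling in which the aldehyde carbon is the reduced, nucleophilic partner. Acetylation of 14 (Ac2O, pyridine) gives the allylic acetate F4; 0.1 M aq. HCl–THF gives the lactol acetate F5; SmI2 (2.2 equiv) in THF–t-BuOH at high dilution generates the C8 ketyl, which adds to the butenolide β-carbon, and the samarium enolate expels acetate to give the exo-methylene lactone 17. The C7/C8 configuration must be confirmed.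

Step 11 (Mitsunobu at C8). The carbinol is hindered and elimination towards the 1(10)-alkene or the lactone is likely. Fallback, from 18 back to 20: invert by oxidation and reduction instead of displacement. Buffered Dess–Martin oxidation (NaHCO3, CH2Cl2, 0 °C) gives the C8 ketone F6, handled cold to avoid migration of the exo-methylene. Luche reduction (NaBH4, CeCl3·7H2O, MeOH, −78 °C), with hydride expected from the more open face anti to the C7–C11 bond, gives the 8R carbinol F7. Acylation with isobutyric anhydride, DMAP and Et3N gives 20. The same F7 would be in hand directly, after silylation, if step 9 delivered the 8R carbinol, and it would then only need this acylation.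

Step 7 (C6 stereocentre). The enantioselectivity of the Ni/Cr coupling with this new iodoacrylate and a Z-enal is unproven. Fallback, from 9 back to 14: set C6 by zinc-catalysed asymmetric alkynylation and build the butenolide stepwise. Me2Zn with the ProPhenol enantiomer that gives Si-face addition adds methyl propiolate 10 to 9 to give the hydroxy ynoate F1. Pd(PPh3)4-catalysed syn-hydrostannation with Bu3SnH puts tin α to the ester, and the Z γ-hydroxy ester lactonises to the 3-stannylbutenolide F2. Iododestannylation (I2, CH2Cl2, 0 °C) gives the 3-iodobutenolide F3. Stille coupling with (tributylstannyl)methanol (Pd(PPh3)4, dioxane, 80 °C) gives 14.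

**Further compounds**
F1 | step 7 | methyl (4R,5Z)-4-hydroxy-9-[(3Z)-5-methoxyoxolan-3-ylidene]-6-methylnon-5-en-2-ynoate | O[C@H](/C=C(/C)CC/C=C1\COC(OC)C1)C#CC(=O)OC
F2 | step 7 | (5R)-5-{(1Z)-5-[(3Z)-5-methoxyoxolan-3-ylidene]-2-methylpent-1-en-1-yl}-3-(tributylstannyl)furan-2(5H)-one | O=C1O[C@H](/C=C(/C)CC/C=C2\COC(OC)C2)C=C1[Sn](CCCC)(CCCC)CCCC
F3 | step 7 | (5R)-3-iodo-5-{(1Z)-5-[(3Z)-5-methoxyoxolan-3-ylidene]-2-methylpent-1-en-1-yl}furan-2(5H)-one | O=C1O[C@H](/C=C(/C)CC/C=C2\COC(OC)C2)C=C1I
F4 | step 9 | {(5R)-5-{(1Z)-5-[(3Z)-5-methoxyoxolan-3-ylidene]-2-methylpent-1-en-1-yl}-2-oxo-2,5-dihydrofuran-3-yl}methyl acetate | O=C1O[C@H](/C=C(/C)CC/C=C2\COC(OC)C2)C=C1COC(C)=O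
F5 | step 9 | {(5R)-5-{(1Z)-5-[(3Z)-5-hydroxyoxolan-3-ylidene]-2-methylpent-1-en-1-yl}-2-oxo-2,5-dihydrofuran-3-yl}methyl acetate | O=C1O[C@H](/C=C(/C)CC/C=C2\COC(O)C2)C=C1COC(C)=O
F6 | step 11 | (3aS,6Z,10Z,11aR)-6-({[tert-butyl(dimethyl)silyl]oxy}methyl)-10-methyl-3-methylidene-3a,8,9,11a-tetrahydrocyclodeca[b]furan-2,4(3H,5H)-dione | C=C1C(=O)O[C@@H]2/C=C(/C)CC/C=C(\CO[Si](C)(C)C(C)(C)C)CC(=O)[C@@H]12
F7 | step 11 | (3aR,4R,6Z,10Z,11aR)-6-({[tert-butyl(dimethyl)silyl]oxy}methyl)-4-hydroxy-10-methyl-3-methylidene-3a,4,5,8,9,11a-hexahydrocyclodeca[b]furan-2(3H)-one | C=C1C(=O)O[C@@H]2/C=C(/C)CC/C=C(\CO[Si](C)(C)C(C)(C)C)C[C@@H](O)[C@@H]12
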